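**Plan**
- Numbering, kept for all intermediates: ring A is the cyclohexanone C1 (carries acyl carbon C7), C2, C3 (ketone), C4 (propenyl C13–C15), C5, C6 (carries C5' of ring B, the tetronate O1'–C2'–C3'–C4'–C5'); C8–C12 is the hexenoyl tail.
- Enabling feature: the ketones C3 and C7 are 1,4-related across C2–C1 of ring A. Enolate polarity cannot build this pairing, but it arises when C3 is made an acyl anion and adds to the methylene end C2 of an enone C2=C1–C7(=O), so the last skeletal cut is C2–C3.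
- Cuts in retrosynthetic order: O–CH3 (protecting group), C2–C3 (ring A), C1–C7, ring B (C3'–C4' and O1'–C2'), C6–C1, C4–C5.
- Forward: C4–C5 joins the C3–C4(–C13–C15) piece to the C5–C6–C5'–C4' piece, C1≡C2 is added at C6, ring B is closed, C7–C12 is attached at C1, ring A is closed, and the methyl ether is removed.
- Stereochemistry: C4 from alkylation of an (S)-4-benzyloxazolidinone imide; C5' and C6 from Sharpless epoxidation with L-(+)-diethyl tartrate followed by SN2 opening at C6; C1 from protonation of the C1=C7 enolate inside the ring-closing step.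

Key step: step 20

Assumption: of the two enantiomers of the aminoindanol-derived triazolium salt, the (5aR,10bS) form is taken as the one that delivers the C1 proton to the ring face remote from the C6 tetronate, the face the substrate itself prefers.
Remark: the carbinol carbon C7 in 29 and 30 is a mixture of epimers; it becomes a ketone in step 19.

Step 1
Reactants: 1 2-methyl-2-vinyloxirane
Product: 2 (2E)-4-bromo-2-methylbut-2-en-1-ol
Conditions: CuBr2, Li2CO3, CHCl3/EtOAc, reflux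
Reagents that add atoms: copper dibromide CuBr2, [Cu+2].[Br-].[Br-]
Why: Copper-assisted conjugate (SN2') opening of the vinyl oxirane by bromide at the alkene terminus is a known way to this bromohydrin and should favour the (E)-alkene that later becomes C5'=C6.

Step 2
Reactants: 2 (2E)-4-bromo-2-methylbut-2-en-1-ol
Product: 3 tert-butyl{[(2E)-4-bromo-2-methylbut-2-en-1-yl]oxy}dimethylsilane
Conditions: t-BuMe2SiCl, imidazole, CH2Cl2, 0 °C
Reagents that add atoms: tert-butyldimethylsilyl chloride, CC(C)(C)[Si](C)(C)Cl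
Why: Silylation of the primary alcohol masks it for the enolate alkylation; the reaction is kept cold and short so the allylic bromide is not displaced by imidazole.

Step 3
Reactants: 4 (3E)-pent-3-enoic acid; 5 (4S)-4-benzyl-1,3-oxazolidin-2-one
Product: 7 (4S)-4-benzyl-3-[(3E)-pent-3-enoyl]-1,3-oxazolidin-2-one, via mixed pivalic anhydride 6 (not isolated)
Conditions: 4, t-BuCOCl, Et3N, THF, −20 °C; then 5, LiCl, −20 °C → rt
Reagents that add atoms: none
Why: N-acylation of the oxazolidinone through the mixed anhydride under amine/LiCl conditions avoids strong base, so the (E)-3-alkene should not move into conjugation.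

Step 4
Reactants: 7 (4S)-4-benzyl-3-[(3E)-pent-3-enoyl]-1,3-oxazolidin-2-one; 3 tert-butyl{[(2E)-4-bromo-2-methylbut-2-en-1-yl]oxy}dimethylsilane
Product: 9 (4S)-4-benzyl-3-[(2S,3E)-2-{(2E)-4-[(tert-butyldimethylsilyl)oxy]-3-methylbut-2-en-1-yl}pent-3-enoyl]-1,3-oxazolidin-2-one, via sodium enolate 8 (not isolated)
Conditions: NaN(SiMe3)2, THF, −78 °C; then 3, −78 → −45 °C; AcOH quench at −78 °C
Reagents that add atoms: none
Why: Evans asymmetric alkylation: the chelated (Z)-dienolate is alkylated at its alpha carbon by the allylic bromide on the face opposite the benzyl group, which forms C4–C5 and sets C4 as S while the (E)-propenyl group stays out of conjugation.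

Step 5
Reactants: 9 (4S)-4-benzyl-3-[(2S,3E)-2-{(2E)-4-[(tert-butyldimethylsilyl)oxy]-3-methylbut-2-en-1-yl}pent-3-enoyl]-1,3-oxazolidin-2-one
Product: 10 (2S,3E)-2-{(2E)-4-[(tert-butyldimethylsilyl)oxy]-3-methylbut-2-en-1-yl}pent-3-en-1-ol
Conditions: LiBH4, MeOH (1 equiv), Et2O, 0 °C
Reagents that add atoms: none
Why: Reductive cleavage of the imide by LiBH4 attacks the exocyclic carbonyl and releases the auxiliary; with C3 at the alcohol level C4 is no longer enolisable.

Step 6
Reactants: 10 (2S,3E)-2-{(2E)-4-[(tert-butyldimethylsilyl)oxy]-3-methylbut-2-en-1-yl}pent-3-en-1-ol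
Product: 11 tert-butyl{[(2S,3E)-2-{(2E)-4-[(tert-butyldimethylsilyl)oxy]-3-methylbut-2-en-1-yl}pent-3-en-1-yl]oxy}diphenylsilane
Conditions: t-BuPh2SiCl, imidazole, CH2Cl2, rt
Reagents that add atoms: tert-butyldiphenylsilyl chloride, CC(C)(C)[Si](Cl)(c1ccccc1)c1ccccc1
Why: Silylation of the C3 hydroxyl with the more acid-stable silyl group lets the allylic silyl ether be removed selectively in the next step.

Step 7
Reactants: 11 tert-butyl{[(2S,3E)-2-{(2E)-4-[(tert-butyldimethylsilyl)oxy]-3-methylbut-2-en-1-yl}pent-3-en-1-yl]oxy}diphenylsilane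
Product: 12 (2E,5S,6E)-5-{[(tert-butyldiphenylsilyl)oxy]methyl}-2-methylocta-2,6-dien-1-ol
Conditions: pyridinium p-toluenesulfonate (cat.), MeOH, rt
Reagents that add atoms: none
Why: Mild acid methanolysis cleaves the primary allylic tert-butyldimethylsilyl ether much faster than the tert-butyldiphenylsilyl ether, freeing the allylic alcohol for directed epoxidation.

Step 8
Reactants: 12 (2E,5S,6E)-5-{[(tert-butyldiphenylsilyl)oxy]methyl}-2-methylocta-2,6-dien-1-ol
Product: 13 [(2S,3S)-3-[(2S,3E)-2-{[(tert-butyldiphenylsilyl)oxy]methyl}pent-3-en-1-yl]-2-methyloxiran-2-yl]methanol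
Conditions: Ti(OiPr)4 (10 mol%), L-(+)-diethyl tartrate (12 mol%), t-BuOOH, 4 Å molecular sieves, CH2Cl2, −20 °C
Reagents that add atoms: tert-butyl hydroperoxide, CC(C)(C)OO
Why: Sharpless asymmetric epoxidation of the (E)-2-methyl allylic alcohol with L-(+)-tartrate gives the (2S,3S)-epoxide under reagent control, setting C5' and C6, while the propenyl alkene, which has no free allylic hydroxyl, is not epoxidised.

Step 9
Reactants: 13 [(2S,3S)-3-[(2S,3E)-2-{[(tert-butyldiphenylsilyl)oxy]methyl}pent-3-en-1-yl]-2-methyloxiran-2-yl]methanol; 14 trimethylsilylacetylene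
Product: 17 (2R,3S,5S,6E)-5-{[(tert-butyldiphenylsilyl)oxy]methyl}-2-methyl-3-[(trimethylsilyl)ethynyl]oct-6-ene-1,2-diol, via lithium acetylide 15 (not isolated), via alkynyldiethylalane 16 (not isolated)
Conditions: 14, n-BuLi, toluene, −78 → 0 °C; Et2AlCl, 0 °C; then 13, toluene, 0 °C → rt; aq. potassium sodium tartrate work-up
Reagents that add atoms: none
Why: Alkynylalane opening of a 2,3-epoxy alcohol: the aluminium alkoxide holds the reagent and the alkynyl group attacks the distal, secondary epoxide carbon C6 with inversion (SN2), forming C6–C1 with C6 as S and leaving the C5'–O bond untouched (C5' becomes R by priority change only).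

Step 10
Reactants: 17 (2R,3S,5S,6E)-5-{[(tert-butyldiphenylsilyl)oxy]methyl}-2-methyl-3-[(trimethylsilyl)ethynyl]oct-6-ene-1,2-diol
Product: 19 (2R,3S,5S,6E)-5-{[(tert-butyldiphenylsilyl)oxy]methyl}-2-hydroxy-2-methyl-3-[(trimethylsilyl)ethynyl]oct-6-enoic acid, via hydroxy aldehyde 18 (not isolated)
Conditions: 2,2,6,6-tetramethylpiperidin-1-oxyl (TEMPO, cat.), NaOCl (cat.), NaClO2, MeCN/phosphate buffer pH 6.7, 35 °C
Reagents that add atoms: sodium chlorite NaClO2, [Na+].[O-]Cl=O
Why: Oxoammonium oxidation of the primary alcohol to aldehyde 18 and chlorite oxidation in the same flask give the alpha-hydroxy acid; the tertiary alcohol cannot be oxidised and the near-neutral buffer should suppress glycol cleavage and alkene chlorination.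

Step 11
Reactants: 19 (2R,3S,5S,6E)-5-{[(tert-butyldiphenylsilyl)oxy]methyl}-2-hydroxy-2-methyl-3-[(trimethylsilyl)ethynyl]oct-6-enoic acid
Product: 20 methyl (2R,3S,5S,6E)-5-{[(tert-butyldiphenylsilyl)oxy]methyl}-2-hydroxy-2-methyl-3-[(trimethylsilyl)ethynyl]oct-6-enoate
Conditions: MeI, KHCO3, DMF, rt
Reagents that add atoms: iodomethane, CI
Why: SN2 O-alkylation of the carboxylate by iodomethane under weak base leaves the tertiary alcohol and the alkynylsilane untouched.

Step 12
Reactants: 20 methyl (2R,3S,5S,6E)-5-{[(tert-butyldiphenylsilyl)oxy]methyl}-2-hydroxy-2-methyl-3-[(trimethylsilyl)ethynyl]oct-6-enoate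
Product: 21 methyl (2R,3S,5S,6E)-5-{[(tert-butyldiphenylsilyl)oxy]methyl}-2-methyl-2-(propanoyloxy)-3-[(trimethylsilyl)ethynyl]oct-6-enoate
Conditions: (EtCO)2O, Sc(OTf)3 (cat.), MeCN/CH2Cl2, −20 → 0 °C
Reagents that add atoms: propanoic anhydride, CCC(=O)OC(=O)CC
Why: Sc(OTf)3-catalysed acylation with an anhydride is a known way to esterify hindered tertiary alcohols at low temperature, where the silyl ether and the alkynylsilane should persist.

Step 13
Reactants: 21 methyl (2R,3S,5S,6E)-5-{[(tert-butyldiphenylsilyl)oxy]methyl}-2-methyl-2-(propanoyloxy)-3-[(trimethylsilyl)ethynyl]oct-6-enoate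
Product: 23 (5R)-5-[(3S,5S,6E)-5-{[(tert-butyldiphenylsilyl)oxy]methyl}-1-(trimethylsilyl)oct-6-en-1-yn-3-yl]-4-methoxy-3,5-dimethylfuran-2(5H)-one, via potassium tetronate 22 (not isolated)
Conditions: KN(SiMe3)2 (2.2 equiv), THF, −78 → 0 °C; then Me2SO4, DMF, 0 °C → rt
Reagents that add atoms: dimethyl sulfate, COS(=O)(=O)OC
Why: Dieckmann condensation: the propanoate enolate attacks the neighbouring methyl ester (5-exo-trig) to close ring B as tetronate salt 22, which the hard electrophile Me2SO4 should alkylate on the C4' oxygen in a dipolar solvent; C5' is quaternary and cannot epimerise.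

Step 14
Reactants: 23 (5R)-5-[(3S,5S,6E)-5-{[(tert-butyldiphenylsilyl)oxy]methyl}-1-(trimethylsilyl)oct-6-en-1-yn-3-yl]-4-methoxy-3,5-dimethylfuran-2(5H)-one
Product: 24 (5R)-5-[(3S,5S,6E)-5-{[(tert-butyldiphenylsilyl)oxy]methyl}oct-6-en-1-yn-3-yl]-4-methoxy-3,5-dimethylfuran-2(5H)-one
Conditions: K2CO3, MeOH, 0 °C → rt
Reagents that add atoms: none
Why: Methoxide-induced protodesilylation of the alkynylsilane; the methyl tetronate and the bulky silyl ether should be stable to K2CO3/MeOH at this temperature.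

Step 15
Reactants: 24 (5R)-5-[(3S,5S,6E)-5-{[(tert-butyldiphenylsilyl)oxy]methyl}oct-6-en-1-yn-3-yl]-4-methoxy-3,5-dimethylfuran-2(5H)-one
Product: 26 (5R)-5-[(3R,5S,6E)-5-{[(tert-butyldiphenylsilyl)oxy]methyl}-2-iodoocta-1,6-dien-3-yl]-4-methoxy-3,5-dimethylfuran-2(5H)-one, via iodoalkenylborane 25 (not isolated)
Conditions: 9-iodo-9-borabicyclo[3.3.1]nonane, hexane/CH2Cl2, −20 °C; then AcOH, 0 °C
Reagents that add atoms: 9-iodo-9-borabicyclo[3.3.1]nonane, IB1C2CCCC1CCC2
Why: Haloboration: B–I adds syn across the terminal alkyne with boron on C2 and iodine on C1, and protodeboronation of 25 by AcOH leaves the Markovnikov 2-iodoalk-1-ene; the internal (E)-alkenes should not react at −20 °C (the C6 descriptor changes to R by priority only).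

Step 16
Reactants: 27 (4E)-hex-4-en-1-ol
Product: 28 (4E)-hex-4-enal
Conditions: TEMPO (cat.), PhI(OAc)2, CH2Cl2, rt; used as a solution
Reagents that add atoms: none
Why: Oxoammonium oxidation (TEMPO/PhI(OAc)2) of a primary alcohol stops at the aldehyde and does not touch the alkene.

Step 17
Reactants: 26 (5R)-5-[(3R,5S,6E)-5-{[(tert-butyldiphenylsilyl)oxy]methyl}-2-iodoocta-1,6-dien-3-yl]-4-methoxy-3,5-dimethylfuran-2(5H)-one; 28 (4E)-hex-4-enal
Product: 29 (5R)-5-[(2E,4S,6S,11E)-4-{[(tert-butyldiphenylsilyl)oxy]methyl}-8-hydroxy-7-methylidenetrideca-2,11-dien-6-yl]-4-methoxy-3,5-dimethylfuran-2(5H)-one (both epimers at the carbinol carbon)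
Conditions: CrCl2 (4 equiv), NiCl2 (2 mol%), DMSO, rt
Reagents that add atoms: none
Why: Nozaki–Hiyama–Kishi coupling: NiCl2-catalysed formation of the alkenylchromium species (trivalent chromium) and its chemoselective addition to the aldehyde form C1–C7 without base, so the tetronate and the enolisable aldehyde are tolerated; the carbinol configuration is not controlled and is erased in step 19.

Step 18
Reactants: 29 (5R)-5-[(2E,4S,6S,11E)-4-{[(tert-butyldiphenylsilyl)oxy]methyl}-8-hydroxy-7-methylidenetrideca-2,11-dien-6-yl]-4-methoxy-3,5-dimethylfuran-2(5H)-one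
Product: 30 (5R)-5-[(2E,4S,6S,11E)-8-hydroxy-4-(hydroxymethyl)-7-methylidenetrideca-2,11-dien-6-yl]-4-methoxy-3,5-dimethylfuran-2(5H)-one
Conditions: Bu4NF, AcOH, THF, 0 °C → rt
Reagents that add atoms: none
Why: Fluoride cleavage of the silyl ether, buffered with AcOH so that neither the tetronate nor the allylic alcohol meets basic fluoride.

Step 19
Reactants: 30 (5R)-5-[(2E,4S,6S,11E)-8-hydroxy-4-(hydroxymethyl)-7-methylidenetrideca-2,11-dien-6-yl]-4-methoxy-3,5-dimethylfuran-2(5H)-one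
Product: 31 (2S,4S,9E)-4-[(2R)-3-methoxy-2,4-dimethyl-5-oxo-2,5-dihydrofuran-2-yl]-5-methylidene-6-oxo-2-[(1E)-prop-1-en-1-yl]undec-9-enal
Conditions: Dess–Martin periodinane (3 equiv), NaHCO3, CH2Cl2, 0 °C → rt; short silica filtration, used at once
Reagents that add atoms: none
Why: Dess–Martin oxidation of both alcohols under bicarbonate buffer gives the aldehyde and the alpha-methylene ketone in one operation; the neutral conditions should preserve C4 and keep C13=C14 out of conjugation.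

Step 20
Reactants: 31 (2S,4S,9E)-4-[(2R)-3-methoxy-2,4-dimethyl-5-oxo-2,5-dihydrofuran-2-yl]-5-methylidene-6-oxo-2-[(1E)-prop-1-en-1-yl]undec-9-enal
Product: 32 (5R)-5-[(1S,2R,5S)-2-[(4E)-hex-4-enoyl]-4-oxo-5-[(1E)-prop-1-en-1-yl]cyclohexyl]-4-methoxy-3,5-dimethylfuran-2(5H)-one
Conditions: (5aR,10bS)-2-(pentafluorophenyl)-5a,10b-dihydro-4H,6H-indeno[2,1-b][1,2,4]triazolo[4,3-d][1,4]oxazin-2-ium tetrafluoroborate (20 mol%), KN(SiMe3)2 (18 mol%), toluene, 23 °C, 0.01 M; carbene pre-formed and freed of HN(SiMe3)2 under vacuum before 31 is added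
Reagents that add atoms: none
Why: The free triazolylidene adds to the C3 aldehyde and a proton shift gives the Breslow intermediate, whose nucleophilic C3 attacks the unsubstituted methylene C2 of the C2=C1–C7 enone; the C1=C7 enolate is then protonated at C1 and the catalyst leaves, giving the C3 ketone (intramolecular Stetter reaction). The closest known reaction type is the enantio- and diastereoselective intramolecular Stetter cyclisation of aldehydes onto alpha-substituted acceptors, where the alpha stereocentre is fixed by proton transfer inside the catalyst-bound adduct. Ring A closes in a 6-endo-trig mode, since both alkene carbons C1 and C2 end up in the ring. C1 is the one new stereocentre: A(1,3) strain between the exocyclic enolate and the C6 tetronate turns that group axial, so the proton should arrive on the opposite face and leave the acyl group cis to C5', and the chiral catalyst is chosen to pass the carbinol proton to the same face. The step needs 1,4- over 1,2-addition and an untouched C4 and C13=C14: benzoin-type addition to the C7 carbonyl is reversible while the conjugate addition is not, and the weakly basic pentafluorophenyl carbene, used without excess base or free amine, limits enolisation of the aldehyde. If C4 epimerises in part, it is alpha to the new ketone, and the equatorial arrangement cis to C6 is the favoured one.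

Step 21
Reactants: 32 (5R)-5-[(1S,2R,5S)-2-[(4E)-hex-4-enoyl]-4-oxo-5-[(1E)-prop-1-en-1-yl]cyclohexyl]-4-methoxy-3,5-dimethylfuran-2(5H)-one
Product: 33 (5R)-5-[(1S,2R,5S)-2-[(4E)-hex-4-enoyl]-4-oxo-5-[(1E)-prop-1-en-1-yl]cyclohexyl]-4-hydroxy-3,5-dimethylfuran-2(5H)-one (CNP0546498.1)
Conditions: LiCl, DMSO, 50 °C; dilute HCl work-up
Reagents that add atoms: none
Why: SN2 demethylation of the methyl tetronate (a vinylogous methyl ester) by chloride in a dipolar aprotic solvent; the departing tetronate is a very weak base, so C1 and C4 should not epimerise.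

**Compound list**
1 | 2-methyl-2-vinyloxirane | C=CC1(C)CO1 | starting material
2 | (2E)-4-bromo-2-methylbut-2-en-1-ol | BrC/C=C(\C)CO | intermediate
3 | tert-butyl{[(2E)-4-bromo-2-methylbut-2-en-1-yl]oxy}dimethylsilane | BrC/C=C(\C)CO[Si](C)(C)C(C)(C)C | intermediate
4 | (3E)-pent-3-enoic acid | C/C=C/CC(=O)O | starting material
5 | (4S)-4-benzyl-1,3-oxazolidin-2-one | O=C1N[C@@H](Cc2ccccc2)CO1 | starting material
6 | (3E)-pent-3-enoic pivalic anhydride | C/C=C/CC(=O)OC(=O)C(C)(C)C | intermediate (not isolated)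
7 | (4S)-4-benzyl-3-[(3E)-pent-3-enoyl]-1,3-oxazolidin-2-one | C/C=C/CC(=O)N1[C@@H](Cc2ccccc2)COC1=O | intermediate
8 | sodium (1Z,3E)-1-[(4S)-4-benzyl-2-oxo-1,3-oxazolidin-3-yl]penta-1,3-dien-1-olate | C/C=C/C=C(\[O-])N1[C@@H](Cc2ccccc2)COC1=O.[Na+] | intermediate (not isolated)
9 | (4S)-4-benzyl-3-[(2S,3E)-2-{(2E)-4-[(tert-butyldimethylsilyl)oxy]-3-methylbut-2-en-1-yl}pent-3-enoyl]-1,3-oxazolidin-2-one | C/C=C/[C@H](C/C=C(\C)CO[Si](C)(C)C(C)(C)C)C(=O)N1[C@@H](Cc2ccccc2)COC1=O | intermediate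
10 | (2S,3E)-2-{(2E)-4-[(tert-butyldimethylsilyl)oxy]-3-methylbut-2-en-1-yl}pent-3-en-1-ol | C/C=C/[C@H](C/C=C(\C)CO[Si](C)(C)C(C)(C)C)CO | intermediate
11 | tert-butyl{[(2S,3E)-2-{(2E)-4-[(tert-butyldimethylsilyl)oxy]-3-methylbut-2-en-1-yl}pent-3-en-1-yl]oxy}diphenylsilane | C/C=C/[C@H](C/C=C(\C)CO[Si](C)(C)C(C)(C)C)CO[Si](c1ccccc1)(c1ccccc1)C(C)(C)C | intermediate
12 | (2E,5S,6E)-5-{[(tert-butyldiphenylsilyl)oxy]methyl}-2-methylocta-2,6-dien-1-ol | C/C=C/[C@H](C/C=C(\C)CO)CO[Si](c1ccccc1)(c1ccccc1)C(C)(C)C | intermediate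
13 | [(2S,3S)-3-[(2S,3E)-2-{[(tert-butyldiphenylsilyl)oxy]methyl}pent-3-en-1-yl]-2-methyloxiran-2-yl]methanol | C/C=C/[C@H](C[C@@H]1O[C@@]1(C)CO)CO[Si](c1ccccc1)(c1ccccc1)C(C)(C)C | intermediate
14 | trimethylsilylacetylene | C#C[Si](C)(C)C | starting material
15 | lithium (trimethylsilyl)acetylide | [Li+].[C-]#C[Si](C)(C)C | intermediate (not isolated)
16 | diethyl[(trimethylsilyl)ethynyl]aluminium | CC[Al](CC)C#C[Si](C)(C)C | intermediate (not isolated)
17 | (2R,3S,5S,6E)-5-{[(tert-butyldiphenylsilyl)oxy]methyl}-2-methyl-3-[(trimethylsilyl)ethynyl]oct-6-ene-1,2-diol | C/C=C/[C@H](C[C@@H](C#C[Si](C)(C)C)[C@@](CO)(C)O)CO[Si](c1ccccc1)(c1ccccc1)C(C)(C)C | intermediate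
18 | (2R,3S,5S,6E)-5-{[(tert-butyldiphenylsilyl)oxy]methyl}-2-hydroxy-2-methyl-3-[(trimethylsilyl)ethynyl]oct-6-enal | C/C=C/[C@H](C[C@@H](C#C[Si](C)(C)C)[C@@](C=O)(C)O)CO[Si](c1ccccc1)(c1ccccc1)C(C)(C)C | intermediate (not isolated)
19 | (2R,3S,5S,6E)-5-{[(tert-butyldiphenylsilyl)oxy]methyl}-2-hydroxy-2-methyl-3-[(trimethylsilyl)ethynyl]oct-6-enoic acid | C/C=C/[C@H](C[C@@H](C#C[Si](C)(C)C)[C@@](C(=O)O)(C)O)CO[Si](c1ccccc1)(c1ccccc1)C(C)(C)C | intermediate
20 | methyl (2R,3S,5S,6E)-5-{[(tert-butyldiphenylsilyl)oxy]methyl}-2-hydroxy-2-methyl-3-[(trimethylsilyl)ethynyl]oct-6-enoate | C/C=C/[C@H](C[C@@H](C#C[Si](C)(C)C)[C@@](C(=O)OC)(C)O)CO[Si](c1ccccc1)(c1ccccc1)C(C)(C)C | intermediate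
21 | methyl (2R,3S,5S,6E)-5-{[(tert-butyldiphenylsilyl)oxy]methyl}-2-methyl-2-(propanoyloxy)-3-[(trimethylsilyl)ethynyl]oct-6-enoate | C/C=C/[C@H](C[C@@H](C#C[Si](C)(C)C)[C@@](C(=O)OC)(C)OC(=O)CC)CO[Si](c1ccccc1)(c1ccccc1)C(C)(C)C | intermediate
22 | potassium (2R)-2-[(3S,5S,6E)-5-{[(tert-butyldiphenylsilyl)oxy]methyl}-1-(trimethylsilyl)oct-6-en-1-yn-3-yl]-2,4-dimethyl-5-oxo-2,5-dihydrofuran-3-olate | C/C=C/[C@H](C[C@@H](C#C[Si](C)(C)C)[C@@]1(C)OC(=O)C(C)=C1[O-])CO[Si](c1ccccc1)(c1ccccc1)C(C)(C)C.[K+] | intermediate (not isolated)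
23 | (5R)-5-[(3S,5S,6E)-5-{[(tert-butyldiphenylsilyl)oxy]methyl}-1-(trimethylsilyl)oct-6-en-1-yn-3-yl]-4-methoxy-3,5-dimethylfuran-2(5H)-one | C/C=C/[C@H](C[C@@H](C#C[Si](C)(C)C)[C@@]1(C)OC(=O)C(C)=C1OC)CO[Si](c1ccccc1)(c1ccccc1)C(C)(C)C | intermediate
24 | (5R)-5-[(3S,5S,6E)-5-{[(tert-butyldiphenylsilyl)oxy]methyl}oct-6-en-1-yn-3-yl]-4-methoxy-3,5-dimethylfuran-2(5H)-one | C/C=C/[C@H](C[C@@H](C#C)[C@@]1(C)OC(=O)C(C)=C1OC)CO[Si](c1ccccc1)(c1ccccc1)C(C)(C)C | intermediate
25 | (5R)-5-[(1Z,3R,5S,6E)-1-(9-borabicyclo[3.3.1]nonan-9-yl)-5-{[(tert-butyldiphenylsilyl)oxy]methyl}-2-iodoocta-1,6-dien-3-yl]-4-methoxy-3,5-dimethylfuran-2(5H)-one | C/C=C/[C@H](C[C@@H](/C(I)=C/B1C2CCCC1CCC2)[C@@]1(C)OC(=O)C(C)=C1OC)CO[Si](c1ccccc1)(c1ccccc1)C(C)(C)C | intermediate (not isolated)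
26 | (5R)-5-[(3R,5S,6E)-5-{[(tert-butyldiphenylsilyl)oxy]methyl}-2-iodoocta-1,6-dien-3-yl]-4-methoxy-3,5-dimethylfuran-2(5H)-one | C/C=C/[C@H](C[C@@H](C(I)=C)[C@@]1(C)OC(=O)C(C)=C1OC)CO[Si](c1ccccc1)(c1ccccc1)C(C)(C)C | intermediate
27 | (4E)-hex-4-en-1-ol | C/C=C/CCCO | starting material
28 | (4E)-hex-4-enal | C/C=C/CCC=O | intermediate
29 | (5R)-5-[(2E,4S,6S,11E)-4-{[(tert-butyldiphenylsilyl)oxy]methyl}-8-hydroxy-7-methylidenetrideca-2,11-dien-6-yl]-4-methoxy-3,5-dimethylfuran-2(5H)-one, both carbinol epimers | C/C=C/[C@H](C[C@@H](C(=C)C(O)CC/C=C/C)[C@@]1(C)OC(=O)C(C)=C1OC)CO[Si](c1ccccc1)(c1ccccc1)C(C)(C)C | intermediate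
30 | (5R)-5-[(2E,4S,6S,11E)-8-hydroxy-4-(hydroxymethyl)-7-methylidenetrideca-2,11-dien-6-yl]-4-methoxy-3,5-dimethylfuran-2(5H)-one, both carbinol epimers | C/C=C/[C@H](C[C@@H](C(=C)C(O)CC/C=C/C)[C@@]1(C)OC(=O)C(C)=C1OC)CO | intermediate
31 | (2S,4S,9E)-4-[(2R)-3-methoxy-2,4-dimethyl-5-oxo-2,5-dihydrofuran-2-yl]-5-methylidene-6-oxo-2-[(1E)-prop-1-en-1-yl]undec-9-enal | O=C[C@H](/C=C/C)C[C@@H](C(=C)C(=O)CC/C=C/C)[C@@]1(C)OC(=O)C(C)=C1OC | intermediate
32 | (5R)-5-[(1S,2R,5S)-2-[(4E)-hex-4-enoyl]-4-oxo-5-[(1E)-prop-1-en-1-yl]cyclohexyl]-4-methoxy-3,5-dimethylfuran-2(5H)-one | C/C=C/CCC(=O)[C@@H]1CC(=O)[C@H](/C=C/C)C[C@@H]1[C@@]1(C)OC(=O)C(C)=C1OC | intermediate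
33 | (5R)-5-[(1S,2R,5S)-2-[(4E)-hex-4-enoyl]-4-oxo-5-[(1E)-prop-1-en-1-yl]cyclohexyl]-4-hydroxy-3,5-dimethylfuran-2(5H)-one | C/C=C/CCC(=O)[C@@H]1CC(=O)[C@H](/C=C/C)C[C@@H]1[C@@]1(C)OC(=O)C(C)=C1O | target

**Totals**
Total steps: 21. Longest linear sequence: 19 (steps 1, 2, 4–15, 17–21).

**Steps most likely to fail**

1. Step 20. The Breslow intermediate may form slowly at the alpha-branched aldehyde. The carbene may instead be held up by 1,2-addition at C7 or add to the enone itself. The basic carbene may enolise the aldehyde, which would scramble C4 or draw C13=C14 into conjugation. Proton delivery at C1 may occur on both faces. The fallback sets out from 31 and returns at 32. SmI2 in THF/MeOH at −78 °C reduces the aldehyde to its ketyl, which adds to the methylene C2 of the enone, forming the same C2–C3 bond by 6-endo radical closure. The samarium enolate is protonated by MeOH at C1 on the face away from the tetronate, giving the cyclohexanol F1 (either C3 epimer). Dess–Martin oxidation of the C3 carbinol then gives 32.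

2. Step 15. The Lewis-acidic boron iodide may demethylate the tetronate or strip the silyl ether, and stray HI may add to the alkenes. The fallback sets out from 24 and returns at 26. Hydrosilylation with Et3SiH and [Cp*Ru(MeCN)3]PF6 (cat.) in CH2Cl2 places silicon on the internal alkyne carbon and gives the 2-(triethylsilyl)alk-1-ene F2. Iododesilylation with N-iodosuccinimide in (CF3)2CHOH at 0 °C then gives 26.

3. Step 12. Acylation of the crowded tertiary hydroxyl may stall, or the Lewis acid may cause loss of a silyl group or elimination of the tertiary alcohol. The fallback sets out from 20 and returns at 23, replacing steps 12 and 13. Heating 20 with ketenylidenetriphenylphosphorane (Ph3P=C=C=O) in toluene adds the hydroxyl across the ketene to give the ester ylide F3. This closes by intramolecular Wittig olefination of the methyl ester carbonyl to the 3-unsubstituted methyl tetronate F4, the ester methoxy becoming the C4' methoxy. Lithiation at C3' with LiN(iPr)2 in THF at −78 °C gives the 3-lithio tetronate F5, which iodomethane methylates to 23.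

**Further compounds**
F1 | step 20 | (5R)-5-[(1S,2R,5S)-2-[(4E)-hex-4-enoyl]-4-hydroxy-5-[(1E)-prop-1-en-1-yl]cyclohexyl]-4-methoxy-3,5-dimethylfuran-2(5H)-one, either carbinol epimer | C/C=C/CCC(=O)[C@@H]1CC(O)[C@H](/C=C/C)C[C@@H]1[C@@]1(C)OC(=O)C(C)=C1OC
F2 | step 15 | (5R)-5-[(3R,5S,6E)-5-{[(tert-butyldiphenylsilyl)oxy]methyl}-2-(triethylsilyl)octa-1,6-dien-3-yl]-4-methoxy-3,5-dimethylfuran-2(5H)-one | C/C=C/[C@H](C[C@@H](C(=C)[Si](CC)(CC)CC)[C@@]1(C)OC(=O)C(C)=C1OC)CO[Si](c1ccccc1)(c1ccccc1)C(C)(C)C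
F3 | step 12 | methyl (2R,3S,5S,6E)-5-{[(tert-butyldiphenylsilyl)oxy]methyl}-2-methyl-2-{[(triphenyl-λ5-phosphanylidene)acetyl]oxy}-3-[(trimethylsilyl)ethynyl]oct-6-enoate | C/C=C/[C@H](C[C@@H](C#C[Si](C)(C)C)[C@@](C(=O)OC)(C)OC(=O)C=P(c1ccccc1)(c1ccccc1)c1ccccc1)CO[Si](c1ccccc1)(c1ccccc1)C(C)(C)C
F4 | step 12 | (5R)-5-[(3S,5S,6E)-5-{[(tert-butyldiphenylsilyl)oxy]methyl}-1-(trimethylsilyl)oct-6-en-1-yn-3-yl]-4-methoxy-5-methylfuran-2(5H)-one | C/C=C/[C@H](C[C@@H](C#C[Si](C)(C)C)[C@@]1(C)OC(=O)C=C1OC)CO[Si](c1ccccc1)(c1ccccc1)C(C)(C)C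
F5 | step 12 | (5R)-5-[(3S,5S,6E)-5-{[(tert-butyldiphenylsilyl)oxy]methyl}-1-(trimethylsilyl)oct-6-en-1-yn-3-yl]-3-lithio-4-methoxy-5-methylfuran-2(5H)-one | C/C=C/[C@H](C[C@@H](C#C[Si](C)(C)C)[C@@]1(C)OC(=O)C([Li])=C1OC)CO[Si](c1ccccc1)(c1ccccc1)C(C)(C)C
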